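**Strategy**

The route rests on disconnecting the C3–C1' bond between the carbinol carbon of ring C and ring B. C3 is an α-hydroxy-acyl carbon, so it is introduced as the ketone of a 3-aryloxy-2-oxopropanoate that already carries ring A through O1–C2. Ring B enters as the free catechol, whose only unhindered C–H ortho to a phenolic OH (2'-OH; para to 4'-OMe) is C1'. A bifunctional cinchona squaramide catalyses the OH-directed asymmetric Friedel–Crafts hydroxyalkylation, which forms C3–C1', sets the C3 stereocentre and, by lactonisation of 2'-OH onto the ester (future C4), closes a temporary benzofuranone. This lactone then transfers its acyl group to ring A to build ring C.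

Key step: step 6

Assumption: the pseudo-enantiomer of the squaramide catalyst (quinidine- or quinine-derived) that delivers the (R) carbinol is identified in a first screen, and the route is written for it.

**Route**

Step 1
Reactants: 1 2,2-dimethyl-1,3-benzodioxol-4-ol; 2 1-bromo-3-methylbut-2-ene (prenyl bromide)
Product: 3 2,2-dimethyl-4-[(3-methylbut-2-en-1-yl)oxy]-1,3-benzodioxole
Conditions: K2CO3, acetone, reflux
Reagents that add atoms: none
Why: Williamson ether synthesis, the phenoxide displacing the primary allylic bromide by SN2.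

Step 2
Reactants: 3 2,2-dimethyl-4-[(3-methylbut-2-en-1-yl)oxy]-1,3-benzodioxole
Product: 5 2,2-dimethyl-5-(2-methylbut-3-en-2-yl)-1,3-benzodioxol-4-ol, via Claisen ortho-dienone 4 (not isolated)
Conditions: N,N-diethylaniline, 190 °C, sealed tube, Ar
Reagents that add atoms: none
Why: Aromatic Claisen [3,3] rearrangement, in which the dimethyl-substituted allyl terminus bonds to the only free ortho carbon (C5, since C3a is blocked) and amine-assisted enolisation of dienone 4 should give the reverse-prenyl phenol.

Step 3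
Reactants: 5 2,2-dimethyl-5-(2-methylbut-3-en-2-yl)-1,3-benzodioxol-4-ol
Product: 6 4-methoxy-2,2-dimethyl-5-(2-methylbut-3-en-2-yl)-1,3-benzodioxole
Conditions: MeI, K2CO3, DMF, 40 °C
Reagents that add atoms: iodomethane, CI
Why: Williamson O-methylation of the hindered phenoxide in a dipolar aprotic solvent.

Step 4
Reactants: 6 4-methoxy-2,2-dimethyl-5-(2-methylbut-3-en-2-yl)-1,3-benzodioxole
Product: 7 3-methoxy-4-(2-methylbut-3-en-2-yl)benzene-1,2-diol
Conditions: TFA–H2O (9:1), 0 °C → rt, Ar
Reagents that add atoms: none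
Why: Acid-catalysed ketal hydrolysis of the catechol acetonide; the monosubstituted alkene should not be protonated under these conditions, and its ortho oxygen is a methyl ether, so no cyclisation is possible.

Step 5
Reactants: 8 3,5-bis(benzyloxy)phenol; 9 ethyl 3-bromo-2-oxopropanoate (ethyl bromopyruvate)
Product: 10 ethyl 3-[3,5-bis(benzyloxy)phenoxy]-2-oxopropanoate
Conditions: NaH, THF, 0 °C; then 9, −20 °C → rt
Reagents that add atoms: none
Why: SN2 O-alkylation of the preformed sodium phenoxide by the carbonyl-activated α-bromo ketone.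

Step 6
Reactants: 7 3-methoxy-4-(2-methylbut-3-en-2-yl)benzene-1,2-diol; 10 ethyl 3-[3,5-bis(benzyloxy)phenoxy]-2-oxopropanoate
Product: 12 (3R)-3-{[3,5-bis(benzyloxy)phenoxy]methyl}-3,7-dihydroxy-6-methoxy-5-(2-methylbut-3-en-2-yl)-1-benzofuran-2(3H)-one, via open hydroxy ester 11 (not isolated)
Conditions: 9-amino-9-deoxy-epi-quinidine or 9-amino-9-deoxy-epi-quinine 3,5-bis(trifluoromethyl)phenyl squaramide (10 mol %, pseudo-enantiomer giving (R)-12), 4 Å MS, CH2Cl2, −20 °C → rt, Ar; then p-TsOH·H2O (10 mol %), toluene, 60 °C, EtOH removed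
Reagents that add atoms: none
Why: The quinuclidine nitrogen of the catalyst hydrogen-bonds the 1-OH of catechol 7 while the squaramide N–H pair binds the 1,2-dicarbonyl of 10, so the phenol attacks the ketone through its ortho carbon C6 (C1' of the target) in a Friedel–Crafts hydroxyalkylation and rearomatises to hydroxy ester 11. The closest known reaction type is the cinchona thiourea- or squaramide-catalysed enantioselective ortho-Friedel–Crafts hydroxyalkylation of electron-rich phenols and naphthols with activated ketones (α-keto esters, trifluoropyruvates, isatins). The only ring closed is the benzofuran-2(3H)-one, by 5-exo-trig addition–elimination of the ortho OH on the ethyl ester with loss of ethanol, which also makes the C–C bond formation irreversible. The C3 stereocentre is set by the catalyst, which exposes one enantiotopic face of the bound ketone to the arene. The step needs ortho regioselectivity (C6 over C5) and chemoselectivity for the catechol over the dialkoxyphenyl ether ring of 10: C6 is ortho to the catalyst-bound OH and para to OMe whereas C5 is flanked by the quaternary side chain, and only the hydrogen-bonded phenol, not the neutral aryl ether, should be nucleophilic enough under these non-acidic conditions.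

Step 7
Reactants: 12 (3R)-3-{[3,5-bis(benzyloxy)phenoxy]methyl}-3,7-dihydroxy-6-methoxy-5-(2-methylbut-3-en-2-yl)-1-benzofuran-2(3H)-one
Product: 13 (3R)-5,7-bis(benzyloxy)-3-[2,3-dihydroxy-4-methoxy-5-(2-methylbut-3-en-2-yl)phenyl]-3-hydroxy-2,3-dihydro-4H-chromen-4-one
Conditions: Me2AlCl (4 equiv), CH2Cl2, −40 °C → rt; then 1 M HCl
Reagents that add atoms: none
Why: Me2AlCl turns the 3-OH into an aluminium alkoxide that chelates and activates the strained aryl-lactone carbonyl for intramolecular Friedel–Crafts acylation (a Fries-type O→C acyl transfer, as in the acylation of polyoxygenated arenes by benzofuran-2(3H)-ones) at the only reachable ortho carbon of the phloroglucinol-type ring, which closes the pyranone and frees the 2'-OH, while the proton-scavenging Lewis acid should spare the vinyl group and C3, having no α-hydrogen, keeps its configuration.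

Step 8
Reactants: 13 (3R)-5,7-bis(benzyloxy)-3-[2,3-dihydroxy-4-methoxy-5-(2-methylbut-3-en-2-yl)phenyl]-3-hydroxy-2,3-dihydro-4H-chromen-4-one
Product: 14 (3R)-3-[2,3-dihydroxy-4-methoxy-5-(2-methylbut-3-en-2-yl)phenyl]-3,5,7-trihydroxy-2,3-dihydro-4H-chromen-4-one
Conditions: BCl3 (8 equiv), pentamethylbenzene (6 equiv), CH2Cl2, −78 °C; then MeOH
Reagents that add atoms: none
Why: Lewis-acid debenzylation with a non-basic cation scavenger, in which BCl3 cleaves the aryl benzyl ethers at low temperature and pentamethylbenzene traps the benzyl cation, should leave the aryl methyl ether, the terminal alkene (which hydrogenolysis would reduce) and the α-ketol untouched.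

**Compound list**

1 | 2,2-dimethyl-1,3-benzodioxol-4-ol | CC1(C)Oc2cccc(O)c2O1 | starting material
2 | 1-bromo-3-methylbut-2-ene (prenyl bromide) | CC(C)=CCBr | starting material
3 | 2,2-dimethyl-4-[(3-methylbut-2-en-1-yl)oxy]-1,3-benzodioxole | CC(C)=CCOc1cccc2OC(C)(C)Oc12 | intermediate
4 | 2,2-dimethyl-5-(2-methylbut-3-en-2-yl)-1,3-benzodioxol-4(5H)-one (racemic Claisen ortho-dienone, not isolated) | C=CC(C)(C)C1C=CC2=C(OC(C)(C)O2)C1=O | intermediate
5 | 2,2-dimethyl-5-(2-methylbut-3-en-2-yl)-1,3-benzodioxol-4-ol | C=CC(C)(C)c1ccc2OC(C)(C)Oc2c1O | intermediate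
6 | 4-methoxy-2,2-dimethyl-5-(2-methylbut-3-en-2-yl)-1,3-benzodioxole | C=CC(C)(C)c1ccc2OC(C)(C)Oc2c1OC | intermediate
7 | 3-methoxy-4-(2-methylbut-3-en-2-yl)benzene-1,2-diol | C=CC(C)(C)c1ccc(O)c(O)c1OC | intermediate
8 | 3,5-bis(benzyloxy)phenol | Oc1cc(OCc2ccccc2)cc(OCc2ccccc2)c1 | starting material
9 | ethyl 3-bromo-2-oxopropanoate (ethyl bromopyruvate) | CCOC(=O)C(=O)CBr | starting material
10 | ethyl 3-[3,5-bis(benzyloxy)phenoxy]-2-oxopropanoate | CCOC(=O)C(=O)COc1cc(OCc2ccccc2)cc(OCc2ccccc2)c1 | intermediate
11 | ethyl (2R)-3-[3,5-bis(benzyloxy)phenoxy]-2-[2,3-dihydroxy-4-methoxy-5-(2-methylbut-3-en-2-yl)phenyl]-2-hydroxypropanoate (not isolated) | C=CC(C)(C)c1cc([C@@](C(=O)OCC)(O)COc2cc(OCc3ccccc3)cc(OCc3ccccc3)c2)c(O)c(O)c1OC | intermediate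
12 | (3R)-3-{[3,5-bis(benzyloxy)phenoxy]methyl}-3,7-dihydroxy-6-methoxy-5-(2-methylbut-3-en-2-yl)-1-benzofuran-2(3H)-one | C=CC(C)(C)c1cc2c(c(O)c1OC)OC(=O)[C@]2(O)COc1cc(OCc2ccccc2)cc(OCc2ccccc2)c1 | intermediate
13 | (3R)-5,7-bis(benzyloxy)-3-[2,3-dihydroxy-4-methoxy-5-(2-methylbut-3-en-2-yl)phenyl]-3-hydroxy-2,3-dihydro-4H-chromen-4-one | C=CC(C)(C)c1cc([C@@]2(O)COc3cc(OCc4ccccc4)cc(OCc4ccccc4)c3C2=O)c(O)c(O)c1OC | intermediate
14 | (3R)-3-[2,3-dihydroxy-4-methoxy-5-(2-methylbut-3-en-2-yl)phenyl]-3,5,7-trihydroxy-2,3-dihydro-4H-chromen-4-one | C=CC(C)(C)c1cc([C@@]2(O)COc3cc(O)cc(O)c3C2=O)c(O)c(O)c1OC | target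

**Step count and risks**

Total steps: 8. Longest linear sequence: 7 steps (steps 1–4, then 6–8, from compound 1).

Steps most likely to fail:

Step 6 (key step). The hydrogen-bond-activated, non-fluorinated and enolisable keto ester may be too weakly electrophilic, so that conversion is slow and the catechol oxidises, or the catalyst may discriminate the ketone faces poorly. The fallback replaces the C–H nucleophile by an aryl-boron nucleophile; it sets out from 6 and 10 and comes back to the route at 12. Directed ortho-lithiation of 6 (n-BuLi, TMEDA, THF, −78 → 0 °C; C7 is the only C–H ortho to an oxygen) and quenching with 2-isopropoxy-4,4,5,5-tetramethyl-1,3,2-dioxaborolane should give 2-[7-methoxy-2,2-dimethyl-6-(2-methylbut-3-en-2-yl)-1,3-benzodioxol-4-yl]-4,4,5,5-tetramethyl-1,3,2-dioxaborolane F1. Rhodium(I)/chiral diene-catalysed enantioselective 1,2-addition of F1 to keto ester 10 (KF, toluene–H2O, rt) should give the acetonide-protected hydroxy ester ethyl (2R)-3-[3,5-bis(benzyloxy)phenoxy]-2-hydroxy-2-[7-methoxy-2,2-dimethyl-6-(2-methylbut-3-en-2-yl)-1,3-benzodioxol-4-yl]propanoate F2. Aqueous TFA as in step 4 then removes the acetonide to give 11, which lactonises to 12.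

Step 7. The Lewis acid may ionise the electron-rich tertiary benzylic carbinol, or acyl transfer from the hindered lactone carbonyl may simply not occur before the benzyl ethers are attacked. The fallback avoids the lactone by keeping the catechol masked and cyclising an open-chain acid; it sets out from 6 and 10 and comes back to the route at 14. Compounds 6 and 10 are taken to F2 as described above, but the acetonide is kept. Saponification (LiOH, THF–H2O) should give (2R)-3-[3,5-bis(benzyloxy)phenoxy]-2-hydroxy-2-[7-methoxy-2,2-dimethyl-6-(2-methylbut-3-en-2-yl)-1,3-benzodioxol-4-yl]propanoic acid F3. Trifluoroacetic anhydride (CH2Cl2, 0 °C) forms the mixed anhydride, which undergoes intramolecular Friedel–Crafts acylation of ring A; NaHCO3/MeOH work-up then cleaves the transient trifluoroacetate to give (3R)-5,7-bis(benzyloxy)-3-hydroxy-3-[7-methoxy-2,2-dimethyl-6-(2-methylbut-3-en-2-yl)-1,3-benzodioxol-4-yl]-2,3-dihydro-4H-chromen-4-one F4. BCl3/pentamethylbenzene (−78 → 0 °C) should then remove both benzyl ethers and the acetonide to give 14.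

Step 5. The phenoxide may attack the ketone carbonyl of the bromopyruvate, the bromopyruvate may self-condense under base, or the product may cyclodehydrate to a benzofuran on acidic purification. The fallback builds the keto ester by epoxide opening and oxidation; it sets out from 8 and comes back to the route at 10. Opening of commercial ethyl oxirane-2-carboxylate at its CH2 carbon by phenol 8 (CsF cat., DMF, 60 °C) should give racemic ethyl 3-[3,5-bis(benzyloxy)phenoxy]-2-hydroxypropanoate F5, and Dess–Martin oxidation (CH2Cl2, rt) should give 10.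

**Further compounds**

F1 | step 6 | 2-[7-methoxy-2,2-dimethyl-6-(2-methylbut-3-en-2-yl)-1,3-benzodioxol-4-yl]-4,4,5,5-tetramethyl-1,3,2-dioxaborolane | C=CC(C)(C)c1cc(B2OC(C)(C)C(C)(C)O2)c2OC(C)(C)Oc2c1OC
F2 | step 6 | ethyl (2R)-3-[3,5-bis(benzyloxy)phenoxy]-2-hydroxy-2-[7-methoxy-2,2-dimethyl-6-(2-methylbut-3-en-2-yl)-1,3-benzodioxol-4-yl]propanoate | C=CC(C)(C)c1cc([C@@](C(=O)OCC)(O)COc2cc(OCc3ccccc3)cc(OCc3ccccc3)c2)c2OC(C)(C)Oc2c1OC
F3 | step 7 | (2R)-3-[3,5-bis(benzyloxy)phenoxy]-2-hydroxy-2-[7-methoxy-2,2-dimethyl-6-(2-methylbut-3-en-2-yl)-1,3-benzodioxol-4-yl]propanoic acid | C=CC(C)(C)c1cc([C@@](C(=O)O)(O)COc2cc(OCc3ccccc3)cc(OCc3ccccc3)c2)c2OC(C)(C)Oc2c1OC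
F4 | step 7 | (3R)-5,7-bis(benzyloxy)-3-hydroxy-3-[7-methoxy-2,2-dimethyl-6-(2-methylbut-3-en-2-yl)-1,3-benzodioxol-4-yl]-2,3-dihydro-4H-chromen-4-one | C=CC(C)(C)c1cc([C@@]2(O)COc3cc(OCc4ccccc4)cc(OCc4ccccc4)c3C2=O)c2OC(C)(C)Oc2c1OC
F5 | step 5 | ethyl 3-[3,5-bis(benzyloxy)phenoxy]-2-hydroxypropanoate (racemic) | CCOC(=O)C(O)COc1cc(OCc2ccccc2)cc(OCc2ccccc2)c1
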